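Ring A of the target (C1–C2–C3–C4–C9–C10) is the carbocycle of (−)-quinic acid, carried as a 2-methylcyclohex-2-enone with its carbonyl at C4 and cis oxygens on C1 (TES) and C2 (TBS). The key step exploits the C1 oxygen stereocentre next to the enone β-carbon C10: in one operation methyl adds to C10 anti to O1 and a but-2-ynyl group alkylates the C9 enolate anti to that methyl, forming C10–CH3 and C9–C8 and the cis-dimethyl pair. The alkyne is a latent C8–C7(=O)–C6(=O)–C5H3 chain whose aldol condensation onto C4 closes ring B as the diosphenol; C1 is then inverted by oxidation and O2-directed reduction, and acylated.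

Key step: step 12

Remarks on the chemistry:
- Numbering (used for all intermediates): ring A C1(O-acyl)–C2(OH)–C3H2–C4–C9(CH3)–C10(H)CH3; ring B C4=C5–C6(=O)–C7(OH)=C8–C9. β is the face of the two methyls, α the opposite face.
- O1 and O2 are carried as two different silyl ethers, not as one cyclic ketal, so that C1 can be unmasked alone once ring B is closed. The two oxygens are told apart on the rigid lactone 7.
- Assumption: 1,2-diones and diosphenols are drawn as single tautomers; nothing in the route depends on which one predominates.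

Step 1
Reactants: 1 (S)-2-methylbutan-1-ol
Product: 2 (S)-2-methylbutanal
Conditions: TEMPO (cat.), KBr (cat.), NaOCl, NaHCO3, CH2Cl2/H2O, 0 °C; dried CH2Cl2 solution used at once
Reagents that add atoms: none
Why: Anelli oxidation (nitroxyl/hypochlorite) converts the primary alcohol into the aldehyde within minutes at 0 °C without touching the α-stereocentre, which is kept intact by using the cold, dried solution of the volatile aldehyde directly.

Step 2
Reactants: 2 (S)-2-methylbutanal; 3 triethyl (E)-4-phosphonocrotonate
Product: 4 ethyl (2E,4E,6S)-6-methylocta-2,4-dienoate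
Conditions: LiN(SiMe3)2, THF, −78 °C; then 2, −78 → 0 °C
Reagents that add atoms: none
Why: Vinylogous Horner–Wadsworth–Emmons olefination, in which the lithium anion of the stabilised phosphonate adds to the aldehyde and loses phosphate to give the new (E)-C4=C5 bond while the (E)-C2=C3 bond is retained, and the low temperature keeps the α-branched aldehyde from epimerising.

Step 3
Reactants: 4 ethyl (2E,4E,6S)-6-methylocta-2,4-dienoate
Product: 5 (2E,4E,6S)-6-methylocta-2,4-dienoic acid
Conditions: LiOH·H2O, THF/MeOH/H2O, rt; then dilute HCl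
Reagents that add atoms: lithium hydroxide, [Li+].[OH-]
Why: Saponification of the ethyl ester gives the acid after acidification; the C6 stereocentre is not acidic and the conjugated (E,E)-diene does not migrate under these conditions.

Step 4
Reactants: 6 (−)-quinic acid
Product: 7 quinide, (1S,3R,4R,5R)-1,3,4-trihydroxy-6-oxabicyclo[3.2.1]octan-7-one
Conditions: TsOH·H2O (cat.), toluene/DMF, reflux, Dean–Stark
Reagents that add atoms: none
Why: Acid-catalysed lactonisation with azeotropic removal of water, in which only the ring hydroxyl cis to the carboxyl group can reach it, so a single bicyclic γ-lactone forms and the two remaining secondary hydroxyls become different (one equatorial, one axial next to the lactone oxygen).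

Step 5
Reactants: 7 quinide
Product: 8 3-O-(tert-butyldimethylsilyl)quinide (silyl ether on the equatorial hydroxyl remote from the lactone bridge, the future O2)
Conditions: TBSCl (1.05 equiv), imidazole, DMF, 0 °C
Reagents that add atoms: tert-butyldimethylsilyl chloride, CC(C)(C)[Si](C)(C)Cl
Why: Selective O-silylation, because in the rigid bicyclic lactone the equatorial secondary hydroxyl remote from the bridge is far more accessible than the axial one next to the lactone oxygen or the tertiary one, so one equivalent of silyl chloride at 0 °C should mark the future O2 alone.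

Step 6
Reactants: 8 3-O-(tert-butyldimethylsilyl)quinide
Product: 9 3-O-(tert-butyldimethylsilyl)-4-O-(triethylsilyl)quinide (TES on the hydroxyl next to the lactone oxygen, the future O1)
Conditions: TESCl, imidazole, DMAP (cat.), DMF, 0 °C → rt
Reagents that add atoms: chlorotriethylsilane, CC[Si](Cl)(CC)CC
Why: O-silylation of the remaining secondary hydroxyl with the smaller, more reactive triethylsilyl chloride, while the tertiary hydroxyl α to the lactone carbonyl does not react with a silyl chloride under these conditions and stays free for step 8.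

Step 7
Reactants: 9 3-O-(tert-butyldimethylsilyl)-4-O-(triethylsilyl)quinide
Product: 10 5-(tert-butyldimethylsilyloxy)-1-(hydroxymethyl)-4-(triethylsilyloxy)cyclohexane-1,3-diol (ring stereocentres as in quinic acid)
Conditions: NaBH4, EtOH, 0 °C → rt
Reagents that add atoms: none
Why: Borohydride reduction of the strained α-oxygenated lactone to the primary alcohol frees the ring hydroxyl that becomes the leaving group and creates the exocyclic 1,2-diol, with the low temperature suppressing silyl migration.

Step 8
Reactants: 10 5-(tert-butyldimethylsilyloxy)-1-(hydroxymethyl)-4-(triethylsilyloxy)cyclohexane-1,3-diol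
Product: 11 3-(tert-butyldimethylsilyloxy)-5-hydroxy-4-(triethylsilyloxy)cyclohexan-1-one (3,4-cis and 4,5-trans)
Conditions: NaIO4, THF/H2O (pH 7 phosphate buffer), 0 °C
Reagents that add atoms: none
Why: Malaprade glycol cleavage, in which periodate cleaves the only free vicinal diol (tertiary hydroxyl and hydroxymethyl) to the ring ketone and formaldehyde while the ring hydroxyl, which has no free neighbour, is untouched.

Step 9
Reactants: 11 3-(tert-butyldimethylsilyloxy)-5-hydroxy-4-(triethylsilyloxy)cyclohexan-1-one
Product: 13 (4S,5R)-5-(tert-butyldimethylsilyloxy)-4-(triethylsilyloxy)cyclohex-2-en-1-one, via mesylate 12 (not isolated)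
Conditions: MsCl, Et3N, CH2Cl2, 0 °C → rt
Reagents that add atoms: none
Why: Mesylation of the β-hydroxy ketone followed in the same flask by amine-induced E1cB elimination gives the conjugated enone, the sulfonate being a far better leaving group than the β-silyloxy group on the other side of the ketone, which fixes the position of the double bond.

Step 10
Reactants: 13 (4S,5R)-5-(tert-butyldimethylsilyloxy)-4-(triethylsilyloxy)cyclohex-2-en-1-one
Product: 14 (4S,5R)-5-(tert-butyldimethylsilyloxy)-2-iodo-4-(triethylsilyloxy)cyclohex-2-en-1-one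
Conditions: I2, pyridine/CH2Cl2, 0 °C → rt
Reagents that add atoms: iodine, II
Why: α-Iodination of the enone by the addition–elimination mechanism (conjugate addition of pyridine, iodination of the enolate, loss of pyridine), which functionalises C9 without a base strong enough to aromatise the ring.

Step 11
Reactants: 14 (4S,5R)-5-(tert-butyldimethylsilyloxy)-2-iodo-4-(triethylsilyloxy)cyclohex-2-en-1-one
Product: 15 (4S,5R)-5-(tert-butyldimethylsilyloxy)-2-methyl-4-(triethylsilyloxy)cyclohex-2-en-1-one
Conditions: Me4Sn, Pd2(dba)3 (cat.), AsPh3, CuI (cat.), NMP, 60 °C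
Reagents that add atoms: tetramethylstannane, C[Sn](C)(C)C
Why: Stille cross-coupling, in which oxidative addition of zerovalent palladium to the vinylic C–I bond, methyl transfer from tin and reductive elimination install the C9 methyl under neutral conditions.

Step 12
Reactants: 15 (4S,5R)-5-(tert-butyldimethylsilyloxy)-2-methyl-4-(triethylsilyloxy)cyclohex-2-en-1-one; 16 1-bromobut-2-yne
Product: 18 2-(but-2-yn-1-yl)-5-(tert-butyldimethylsilyloxy)-2,3-dimethyl-4-(triethylsilyloxy)cyclohexan-1-one (methyls cis on the β-face; butynyl group and both silyloxy groups on the α-face), via lithium enolate 17 (not isolated)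
Conditions: Me2CuLi (from MeLi and CuI), Et2O, −78 → −40 °C; then HMPA, 16, THF, −78 → 0 °C
Reagents that add atoms: lithium dimethylcuprate, [Li+].C[Cu-]C
Why: Conjugate addition of the cuprate to the β-carbon C10 gives the lithium enolate 17 (C4–OLi, C4=C9), which is C-alkylated at C9 by SN2 displacement of bromide from 16 once HMPA is added; the closest known reaction type is the tandem cuprate addition–enolate alkylation of 2-methylcyclohex-2-enones, which gives 2,3-cis-dimethyl products. No ring is closed. C10 is set by the C1 silyloxy group: the cuprate attacks axially on the face opposite the pseudoaxial O1 (and opposite O2), so the new methyl ends trans to both oxygens. C9 is set by the new C10 methyl: to avoid allylic strain with the C9 methyl it sits pseudoaxial on the enolate and the electrophile enters axially from the other face, so the two methyls end cis. The step needs C- over O-alkylation and SN2 over SN2' attack, secured by the unhindered primary propargylic bromide with its methyl-capped alkyne terminus, and it needs the regiodefined enolate to react before proton transfer can form the C3 enolate that would expel the C2 silyloxy group, secured by the reactive electrophile, HMPA and low temperature.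

Step 13
Reactants: 18 2-(but-2-yn-1-yl)-5-(tert-butyldimethylsilyloxy)-2,3-dimethyl-4-(triethylsilyloxy)cyclohexan-1-one
Product: 19 1-[4-(tert-butyldimethylsilyloxy)-1,2-dimethyl-6-oxo-3-(triethylsilyloxy)cyclohexyl]butane-2,3-dione (configuration as in 18)
Conditions: RuO2·xH2O (cat.), NaIO4, CCl4/MeCN/H2O, 0 °C
Reagents that add atoms: sodium periodate, [Na+].[O-]I(=O)(=O)=O
Why: Ruthenium tetroxide oxidation of the internal alkyne (catalytic RuO2 reoxidised by periodate) gives the 1,2-diketone at 0 °C within minutes, fast enough that the ketone, the silyl ethers and the stereocentres are not affected.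

Step 14
Reactants: 19 1-[4-(tert-butyldimethylsilyloxy)-1,2-dimethyl-6-oxo-3-(triethylsilyloxy)cyclohexyl]butane-2,3-dione
Product: 21 bicyclic dienone with C7–OTBS (silylated diosphenol), C1α–OTES, C2α–OTBS and C9β/C10β-methyls, via diosphenol 20 (not isolated)
Conditions: K2CO3 (0.3 equiv), MeOH, 0 °C → rt; evaporate; then TBSCl, imidazole, DMF, rt
Reagents that add atoms: tert-butyldimethylsilyl chloride, CC(C)(C)[Si](C)(C)Cl
Why: Intramolecular aldol condensation, in which carbonate enolises the acidic dione methyl C5, which adds to the C4 ketone (6-enolendo-exo-trig), and dehydration plus enolisation of C7=O towards C8 gives the cross-conjugated diosphenol as the thermodynamic sink, whose acidic enol hydroxyl is then silylated; the mild base is meant to leave the β-silyloxy group on C2 in place, and no stereocentre is formed.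

Step 15
Reactants: 21 bicyclic dienone with C7–OTBS, C1α–OTES, C2α–OTBS
Product: 22 bicyclic dienone with C7–OTBS, C1α–OH, C2α–OTBS
Conditions: PPTS, MeOH/CH2Cl2, 0 °C → rt
Reagents that add atoms: none
Why: Acid-catalysed methanolysis of a silyl ether, selective for the triethylsilyl ether on O1 over the two far more acid-stable tert-butyldimethylsilyl ethers (alkyl on O2, enol on O7).

Step 16
Reactants: 22 bicyclic dienone with C7–OTBS, C1α–OH, C2α–OTBS
Product: 23 C1 ketone with C7–OTBS and C2α–OTBS
Conditions: DMP, CH2Cl2, rt
Reagents that add atoms: none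
Why: Dess–Martin oxidation of the hindered secondary alcohol to the C1 ketone under conditions that do not enolise towards C2 or C10, with the diosphenol masked as its silyl ether.

Step 17
Reactants: 23 C1 ketone with C7–OTBS and C2α–OTBS
Product: 24 C1 ketone with free C2α–OH and free diosphenol
Conditions: HF·pyridine, THF, 0 °C → rt; product used at once
Reagents that add atoms: none
Why: Fluoride-induced desilylation with hydrogen fluoride–pyridine removes both silyl ethers under acidic, non-basic conditions, so that neither α-ketol isomerisation nor vinylogous β-elimination of O2 is triggered.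

Step 18
Reactants: 24 C1 ketone with free C2α–OH and free diosphenol
Product: 25 triol with C1β–OH, C2α–OH and free diosphenol
Conditions: Me4NBH(OAc)3, MeCN/AcOH, −20 → 0 °C
Reagents that add atoms: none
Why: Hydroxyl-directed triacetoxyborohydride reduction (Evans–Saksena type), in which the axial C2 hydroxyl on the α-face binds boron and delivers hydride to the α-face of the adjacent C1 carbonyl, whose β-face is also shielded by the axial C9 methyl, so the new C1 hydroxyl should end β (trans to O2, cis to both methyls), while the dienone carbonyl C6, which has no sp3 carbinol neighbour, is not reduced by this mild reagent.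

Step 19
Reactants: 25 triol with C1β–OH, C2α–OH and free diosphenol
Product: 26 bicyclic dienone with C7–OTBS, C2α–OTBS and free C1β–OH
Conditions: TBSCl (2.5 equiv), imidazole, DMF, 0 °C → rt
Reagents that add atoms: tert-butyldimethylsilyl chloride, CC(C)(C)[Si](C)(C)Cl
Why: Selective O-silylation, in which the acidic diosphenol hydroxyl and the unhindered axial C2 hydroxyl react whereas the C1 hydroxyl, syn-axial to the C9 methyl and flanked by C10–CH3, is too hindered for the bulky silyl chloride and stays free.

Step 20
Reactants: 26 bicyclic dienone with C7–OTBS, C2α–OTBS and free C1β–OH; 5 (2E,4E,6S)-6-methylocta-2,4-dienoic acid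
Product: 28 bis-TBS ether of the target (C1β dienoate, C2α–OTBS, C7–OTBS), via mixed anhydride 27 (not isolated)
Conditions: 5, 2,4,6-trichlorobenzoyl chloride, Et3N, THF, rt; then 26, DMAP, toluene, rt → 40 °C
Reagents that add atoms: none
Why: Yamaguchi esterification, in which DMAP attacks the mixed anhydride at the less hindered dienoyl carbonyl to give an acylpyridinium ion reactive enough to acylate the hindered C1 hydroxyl with retention at C1 and without isomerising the (E,E)-diene.

Step 21
Reactants: 28 bis-TBS ether of the target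
Product: 29 Septeremophilane G
Conditions: HF·pyridine, pyridine, THF, 0 °C → rt
Reagents that add atoms: none
Why: Fluoride-induced desilylation with pyridine-buffered hydrogen fluoride frees the C2 hydroxyl and the diosphenol under conditions that leave the dienoate untouched, and acyl migration is not possible because O1 and O2 are trans-diaxial.

Compound list
1 | (S)-2-methylbutan-1-ol | CC[C@H](C)CO | starting material
2 | (S)-2-methylbutanal | CC[C@H](C)C=O | intermediate
3 | triethyl (E)-4-phosphonocrotonate | CCOC(=O)/C=C/CP(=O)(OCC)OCC | starting material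
4 | ethyl (2E,4E,6S)-6-methylocta-2,4-dienoate | CC[C@H](C)/C=C/C=C/C(=O)OCC | intermediate
5 | (2E,4E,6S)-6-methylocta-2,4-dienoic acid | CC[C@H](C)/C=C/C=C/C(=O)O | intermediate
6 | (−)-quinic acid | C1[C@H]([C@H]([C@@H](C[C@@]1(C(=O)O)O)O)O)O | starting material
7 | quinide, (1S,3R,4R,5R)-1,3,4-trihydroxy-6-oxabicyclo[3.2.1]octan-7-one | C1[C@H]([C@H]([C@@H](C[C@@]1(C2=O)O)O2)O)O | intermediate
8 | 3-O-(tert-butyldimethylsilyl)quinide | C1[C@H]([C@H]([C@@H](C[C@@]1(C2=O)O)O2)O)O[Si](C)(C)C(C)(C)C | intermediate
9 | 3-O-(tert-butyldimethylsilyl)-4-O-(triethylsilyl)quinide | C1[C@H]([C@H]([C@@H](C[C@@]1(C2=O)O)O2)O[Si](CC)(CC)CC)O[Si](C)(C)C(C)(C)C | intermediate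
10 | 5-(tert-butyldimethylsilyloxy)-1-(hydroxymethyl)-4-(triethylsilyloxy)cyclohexane-1,3-diol | C1[C@H]([C@H]([C@@H](C[C@@]1(CO)O)O)O[Si](CC)(CC)CC)O[Si](C)(C)C(C)(C)C | intermediate
11 | 3-(tert-butyldimethylsilyloxy)-5-hydroxy-4-(triethylsilyloxy)cyclohexan-1-one | C1[C@H]([C@H]([C@@H](CC1=O)O)O[Si](CC)(CC)CC)O[Si](C)(C)C(C)(C)C | intermediate
12 | 5-methanesulfonate of 11 | C1[C@H]([C@H]([C@@H](CC1=O)OS(C)(=O)=O)O[Si](CC)(CC)CC)O[Si](C)(C)C(C)(C)C | intermediate (not isolated)
13 | (4S,5R)-5-(tert-butyldimethylsilyloxy)-4-(triethylsilyloxy)cyclohex-2-en-1-one | O=C1C=C[C@H](O[Si](CC)(CC)CC)[C@H](O[Si](C)(C)C(C)(C)C)C1 | intermediate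
14 | (4S,5R)-5-(tert-butyldimethylsilyloxy)-2-iodo-4-(triethylsilyloxy)cyclohex-2-en-1-one | O=C1C(I)=C[C@H](O[Si](CC)(CC)CC)[C@H](O[Si](C)(C)C(C)(C)C)C1 | intermediate
15 | (4S,5R)-5-(tert-butyldimethylsilyloxy)-2-methyl-4-(triethylsilyloxy)cyclohex-2-en-1-one (key-step precursor) | O=C1C(C)=C[C@H](O[Si](CC)(CC)CC)[C@H](O[Si](C)(C)C(C)(C)C)C1 | intermediate
16 | 1-bromobut-2-yne | CC#CCBr | starting material
17 | lithium enolate of the conjugate adduct (C4–OLi, C4=C9; C10 methyl trans to O1 and O2) | [Li]OC1=C(C)[C@@H](C)[C@H](O[Si](CC)(CC)CC)[C@H](O[Si](C)(C)C(C)(C)C)C1 | intermediate (not isolated)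
18 | 2-(but-2-yn-1-yl)-5-(tert-butyldimethylsilyloxy)-2,3-dimethyl-4-(triethylsilyloxy)cyclohexan-1-one (key-step product) | O=C1C[C@@H](O[Si](C)(C)C(C)(C)C)[C@@H](O[Si](CC)(CC)CC)[C@H](C)[C@@]1(C)CC#CC | intermediate
19 | 1-[4-(tert-butyldimethylsilyloxy)-1,2-dimethyl-6-oxo-3-(triethylsilyloxy)cyclohexyl]butane-2,3-dione | O=C1C[C@@H](O[Si](C)(C)C(C)(C)C)[C@@H](O[Si](CC)(CC)CC)[C@H](C)[C@@]1(C)CC(=O)C(C)=O | intermediate
20 | 7-(tert-butyldimethylsilyloxy)-3-hydroxy-4a,5-dimethyl-6-(triethylsilyloxy)-5,6,7,8-tetrahydronaphthalen-2(4aH)-one (C1α–OTES, C2α–OTBS) | CC[Si](CC)(CC)O[C@@H]1[C@H](O[Si](C)(C)C(C)(C)C)CC2=CC(=O)C(O)=C[C@]2(C)[C@H]1C | intermediate (not isolated)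
21 | 3,7-bis(tert-butyldimethylsilyloxy)-4a,5-dimethyl-6-(triethylsilyloxy)-5,6,7,8-tetrahydronaphthalen-2(4aH)-one | CC[Si](CC)(CC)O[C@@H]1[C@H](O[Si](C)(C)C(C)(C)C)CC2=CC(=O)C(O[Si](C)(C)C(C)(C)C)=C[C@]2(C)[C@H]1C | intermediate
22 | 3,7-bis(tert-butyldimethylsilyloxy)-6-hydroxy-4a,5-dimethyl-5,6,7,8-tetrahydronaphthalen-2(4aH)-one (C1α–OH) | O[C@@H]1[C@H](O[Si](C)(C)C(C)(C)C)CC2=CC(=O)C(O[Si](C)(C)C(C)(C)C)=C[C@]2(C)[C@H]1C | intermediate
23 | 3,7-bis(tert-butyldimethylsilyloxy)-4a,5-dimethyl-7,8-dihydronaphthalene-2,6(4aH,5H)-dione | O=C1[C@H](O[Si](C)(C)C(C)(C)C)CC2=CC(=O)C(O[Si](C)(C)C(C)(C)C)=C[C@]2(C)[C@H]1C | intermediate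
24 | 3,7-dihydroxy-4a,5-dimethyl-7,8-dihydronaphthalene-2,6(4aH,5H)-dione | O=C1[C@H](O)CC2=CC(=O)C(O)=C[C@]2(C)[C@H]1C | intermediate
25 | 3,6,7-trihydroxy-4a,5-dimethyl-5,6,7,8-tetrahydronaphthalen-2(4aH)-one (C1β–OH, C2α–OH) | O[C@H]1[C@H](O)CC2=CC(=O)C(O)=C[C@]2(C)[C@H]1C | intermediate
26 | 3,7-bis(tert-butyldimethylsilyloxy)-6-hydroxy-4a,5-dimethyl-5,6,7,8-tetrahydronaphthalen-2(4aH)-one (C1β–OH) | O[C@H]1[C@H](O[Si](C)(C)C(C)(C)C)CC2=CC(=O)C(O[Si](C)(C)C(C)(C)C)=C[C@]2(C)[C@H]1C | intermediate
27 | (2E,4E,6S)-6-methylocta-2,4-dienoic 2,4,6-trichlorobenzoic anhydride | CC[C@H](C)/C=C/C=C/C(=O)OC(=O)c1c(Cl)cc(Cl)cc1Cl | intermediate (not isolated)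
28 | bis-TBS ether of Septeremophilane G (C1β dienoate, C2α–OTBS, C7–OTBS) | CC[C@H](C)/C=C/C=C/C(=O)O[C@H]1[C@H](O[Si](C)(C)C(C)(C)C)CC2=CC(=O)C(O[Si](C)(C)C(C)(C)C)=C[C@]2(C)[C@H]1C | intermediate
29 | Septeremophilane G | CC[C@H](C)/C=C/C=C/C(=O)O[C@H]1[C@H](O)CC2=CC(=O)C(O)=C[C@]2(C)[C@H]1C | target

Total step count: 21. Longest linear sequence: 18 steps (steps 4–21, from (−)-quinic acid); the acid 5 is made in 3 steps and joins at step 20.

Steps most likely to fail

Step 12. The copper-containing enolate may alkylate too slowly, so that proton exchange with the product forms the C3 enolate and the C2 silyloxy group is lost by β-elimination. The fallback separates the two bond formations and sets out from 15. Me2CuLi with Me3SiCl and Et3N in THF at −78 °C should give, by the same anti addition, the trimethylsilyl enol ether of the conjugate adduct F1, which is isolated free of copper salts. MeLi in THF at 0 °C cleaves its O–Si bond to the pure lithium enolate 17, and alkylation with 16 in THF/HMPA comes back to the route at 18.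

Step 14. Under equilibrating base, deprotonation at C3 with β-elimination of the C2 silyloxy group from the C4 ketone, or reversible bridged aldol modes, may outrun the ring closure. The fallback makes the ring in two irreversible stages and sets out from 19. LiN(SiMe3)2 (1 equiv, THF, −78 °C) deprotonates the dione methyl C5 kinetically and a cold quench should give the aldol adduct with a tertiary C4 hydroxyl F2 (either C4 epimer). Dehydration with Burgess reagent (benzene, 50 °C) and tautomerisation give 20, which is silylated as in step 14 to come back to the route at 21.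

Step 20. Acyl transfer to the axial C1 hydroxyl, syn-axial to the C9 methyl, may be so slow that the mixed anhydride is diverted to the symmetrical anhydride or the dienoate isomerises. The fallback builds the dienoate on the substrate and sets out from 26. 2-(Diethoxyphosphoryl)acetyl chloride (pyridine, DMAP, CH2Cl2), a small and very reactive acyl donor, should give the C1 diethylphosphonoacetate F3. Aldehyde 2 and (triphenylphosphoranylidene)acetaldehyde (CH2Cl2, rt) give (S,E)-4-methylhex-2-enal F4. Horner–Wadsworth–Emmons olefination of F3 with F4 under LiCl/iPr2NEt in MeCN forms the (2E,4E)-dienoate in place and comes back to the route at 28.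

Further compounds
F1 | step 12 | trimethylsilyl enol ether of the conjugate adduct (C4–OSiMe3, C4=C9; C10 methyl trans to O1 and O2) | C[Si](C)(C)OC1=C(C)[C@@H](C)[C@H](O[Si](CC)(CC)CC)[C@H](O[Si](C)(C)C(C)(C)C)C1
F2 | step 14 | aldol adduct, 7-(tert-butyldimethylsilyloxy)-8a-hydroxy-4a,5-dimethyl-6-(triethylsilyloxy)octahydronaphthalene-2,3-dione (C4 hydroxyl, either epimer) | CC[Si](CC)(CC)O[C@@H]1[C@H](O[Si](C)(C)C(C)(C)C)CC2(O)CC(=O)C(=O)C[C@]2(C)[C@H]1C
F3 | step 20 | C1β 2-(diethoxyphosphoryl)acetate of 26 | CCOP(=O)(OCC)CC(=O)O[C@H]1[C@H](O[Si](C)(C)C(C)(C)C)CC2=CC(=O)C(O[Si](C)(C)C(C)(C)C)=C[C@]2(C)[C@H]1C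
F4 | step 20 | (S,E)-4-methylhex-2-enal | CC[C@H](C)/C=C/C=O
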